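**Retrosynthetic overview**

1. Ring numbering: C1 (O-angelate), C2 (side chain), C3, C4 (OAc), C5 (Me), C6; side chain C1′–C7′. The three esters go on last (both acetates together, then the angelate) onto a keto-diol in which C1 is still a ketone.
2. C4–O (axial) and C1–O (equatorial) come from two substrate-controlled hydride additions to a cyclohexane-1,4-dione. The two carbonyls are told apart by a temporary ring: the C1 carbonyl and the 1,5-related C4′ hydroxyl close to a trans-fused tetrahydropyran methyl ketal, which also relays the side-chain configuration to the epimerisable ring centres C2 and C5.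
3. Key disconnection: C5–C6 and C2–C3 in one operation, a [3+3] annulation of methyl ketone 7 (C6–C1–C2 as α,α′-bis-nucleophile, carrying the whole side chain) with nitroallylic pivalate 13 (C5–C4–C3 as 1,3-bis-electrophile, NO2 as latent C4 carbonyl).
4. Enabling feature: the 1,4-placement of the two oxygenated carbons C1 and C4 in the cyclohexane ring. Each bond to be made joins a carbon α to C1 with a carbon α to C4 (enolate plus nitroalkene polarity), and every ring stereocentre so created is α to C=O or NO2 and can be corrected afterwards.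
5. Ring order: cyclohexane ring (step 9), then the temporary pyran ring (step 11), opened again in step 12. Side chain: C2′ is bought in hemiester 1, C4′ is set by CBS reduction.

Key step: step 9

Remark: 1 is taken as the commercial enantioenriched (R)-hemiester; compounds 15 to 19 are carried as mixtures of ring epimers by design, so their SMILES show no ring stereodescriptors.

**Route**

Step 1
Reactants: 1 (3R)-5-methoxy-3-methyl-5-oxopentanoic acid (monomethyl (R)-3-methylglutarate)
Product: 3 methyl (3R)-3,7-dimethyl-5-oxooct-6-enoate, via acid chloride 2 (not isolated)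
Conditions: (COCl)2, cat. DMF, CH2Cl2, 0 → 20 °C; evaporate; Me2C=CHMgBr, CuI (10 mol%), THF, −78 °C
Reagents that add atoms: (2-methylprop-1-en-1-yl)magnesium bromide, CC(C)=C[Mg]Br
Why: Copper-catalysed acylation of an alkenyl Grignard reagent by an acid chloride should give the β,β-dimethyl enone at −78 °C without attack on the methyl ester or conjugate addition to the hindered product, and the bought stereocentre (β to both carbonyls) is not touched.

Step 2
Reactants: 3 methyl (3R)-3,7-dimethyl-5-oxooct-6-enoate
Product: 4 methyl (3R,5R)-5-hydroxy-3,7-dimethyloct-6-enoate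
Conditions: (S)-2-methyl-CBS-oxazaborolidine [(3aS)-1-methyl-3,3-diphenyltetrahydro-1H,3H-pyrrolo[1,2-c][1,3,2]oxazaborole] (15 mol%), catecholborane, PhMe, −78 °C; MeOH; pH 7 buffer
Reagents that add atoms: none
Why: Corey–Bakshi–Shibata reduction, in which the alkenyl group acts as the large substituent so that the (S)-catalyst should deliver hydride to give the (R)-allylic alcohol under catalyst control, while catecholborane spares the ester and the trisubstituted alkene.

Step 3
Reactants: 4 methyl (3R,5R)-5-hydroxy-3,7-dimethyloct-6-enoate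
Product: 5 methyl (3R,5R)-3,7-dimethyl-5-[(triethylsilyl)oxy]oct-6-enoate
Conditions: Et3SiCl, imidazole, CH2Cl2, 0 °C
Reagents that add atoms: chlorotriethylsilane, CC[Si](Cl)(CC)CC
Why: Standard silylation of a secondary allylic alcohol with a group that survives organomagnesium reagents, lithium amide and buffered aqueous titanium but is removed by mild acid in step 11.

Step 4
Reactants: 5 methyl (3R,5R)-3,7-dimethyl-5-[(triethylsilyl)oxy]oct-6-enoate
Product: 6 (3R,5R)-N-methoxy-N,3,7-trimethyl-5-[(triethylsilyl)oxy]oct-6-enamide
Conditions: MeNH(OMe)·HCl, i-PrMgCl, THF, −20 → 0 °C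
Reagents that add atoms: N,O-dimethylhydroxylamine hydrochloride, CNOC.Cl
Why: Direct ester-to-Weinreb amide conversion by the chloromagnesium amide of N,O-dimethylhydroxylamine, a reaction that leaves silyl ether, alkene and both stereocentres untouched.

Step 5
Reactants: 6 (3R,5R)-N-methoxy-N,3,7-trimethyl-5-[(triethylsilyl)oxy]oct-6-enamide
Product: 7 (4R,6R)-4,8-dimethyl-6-[(triethylsilyl)oxy]non-7-en-2-one
Conditions: MeMgBr, THF, 0 °C; aq. NH4Cl
Reagents that add atoms: methylmagnesium bromide, C[Mg]Br
Why: Weinreb ketone synthesis, in which the chelated tetrahedral intermediate prevents over-addition and should give the methyl ketone cleanly.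

Step 6
Reactants: 8 2-nitroethan-1-ol; 9 acetaldehyde
Product: 10 2-nitrobutane-1,3-diol (diastereomer mixture)
Conditions: K2CO3 (5 mol%), MeOH, 0 °C
Reagents that add atoms: none
Why: Henry (nitroaldol) reaction of a primary nitroalkane with acetaldehyde; the diastereomer mixture is irrelevant because both stereocentres are destroyed in step 8.

Step 7
Reactants: 10 2-nitrobutane-1,3-diol
Product: 11 3-hydroxy-2-nitrobutyl 2,2-dimethylpropanoate
Conditions: t-BuCOCl (1.0 equiv), pyridine, CH2Cl2, −30 °C
Reagents that add atoms: pivaloyl chloride, CC(C)(C)C(Cl)=O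
Why: Selective acylation of the primary hydroxyl by a bulky acid chloride at low temperature, with pyridine too weak a base to trigger retro-Henry cleavage or elimination.

Step 8
Reactants: 11 3-hydroxy-2-nitrobutyl 2,2-dimethylpropanoate
Product: 13 (2E)-2-nitrobut-2-en-1-yl 2,2-dimethylpropanoate, via mesylate 12 (not isolated)
Conditions: MsCl, i-Pr2NEt (2.1 equiv), CH2Cl2, −30 → 0 °C
Reagents that add atoms: none
Why: Mesylation of the β-nitro alcohol followed by E1cB elimination through the nitronate, in which mesylate leaves far more readily than pivalate, should give the conjugated trisubstituted nitroalkene, and the hindered amine avoids conjugate addition to the product.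

Step 9
Reactants: 7 (4R,6R)-4,8-dimethyl-6-[(triethylsilyl)oxy]non-7-en-2-one; 13 (2E)-2-nitrobut-2-en-1-yl 2,2-dimethylpropanoate
Product: 16 5-methyl-2-[(2R,4R)-6-methyl-4-[(triethylsilyl)oxy]hept-5-en-2-yl]-4-nitrocyclohexan-1-one (ring epimers), via lithium enolate 14 (not isolated), via nitrodienone 15 (not isolated)
Conditions: LiN(i-Pr)2 (1.05 equiv), THF, −78 °C; 13, −78 → −40 °C; then AcOH (1.1 equiv), pyrrolidine (0.3 equiv), −40 → 20 °C
Reagents that add atoms: none
Why: Kinetic deprotonation of the methyl ketone at CH3 gives lithium enolate 14, which adds in conjugate fashion to the CHMe terminus of nitroallylic pivalate 13 (bond C6–C5); the lithium nitronate expels pivalate (E1cB, overall SN2′, pivalate being too poor a leaving group for direct displacement) to unveil the 2-nitro-1-alkene 15, and pyrrolidinium-mediated enamine formation toward the internal α′-methylene then closes the ring by intramolecular Michael addition onto the liberated terminal CH2 (bond C2–C3). The closest known reaction type is the [3+3] carbocyclisation of 2-nitroallylic esters (1,3-bis-electrophiles with a latent central carbonyl) with ketone enamines or enolates, run here with a regiodefined lithium enolate for the first bond and enamine catalysis for the second. The cyclohexanone ring is closed in a 6-endo-trig Michael mode, the only productive one for 15 because closure through the other α-carbon would give a cyclobutane. Of the three new ring stereocentres, C5 arises in the intermolecular step without control from the remote side chain, whereas C2 and C4 are α to C=O and NO2 and are expected to settle into the all-equatorial arrangement relative to C5; none has to be right at this stage, because C4 is erased in step 10 and C2 and C5 then both become epimerisable α-carbonyl centres that step 11 funnels into one configuration. The selectivity the step does need is constitutional: the methyl carbon must bond to the CHMe terminus and the methylene carbon to the CH2 terminus, which is secured by kinetic enolate formation at CH3, by the order of events that 13 imposes (β-carbon first, liberated CH2 second) and by ring size. C- over O-alkylation is secured by the soft nitroalkene acceptor.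

Step 10
Reactants: 16 5-methyl-2-[(2R,4R)-6-methyl-4-[(triethylsilyl)oxy]hept-5-en-2-yl]-4-nitrocyclohexan-1-one (ring epimers)
Product: 18 2-methyl-5-[(2R,4R)-6-methyl-4-[(triethylsilyl)oxy]hept-5-en-2-yl]cyclohexane-1,4-dione (ring epimers), via sodium nitronate 17 (not isolated)
Conditions: NaOMe, MeOH, 0 °C; then aq. TiCl3, NH4OAc (pH 5–6), THF, 20 °C
Reagents that add atoms: water, O
Why: Reductive Nef reaction, in which aqueous trivalent titanium reduces the nitronate to the imine that hydrolyses to the ketone at buffered pH, leaving alkene, silyl ether and the existing ketone intact while the C4 stereocentre disappears and C5 becomes epimerisable.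

Step 11
Reactants: 18 2-methyl-5-[(2R,4R)-6-methyl-4-[(triethylsilyl)oxy]hept-5-en-2-yl]cyclohexane-1,4-dione (ring epimers)
Product: 21 (2R,4R,4aS,7S,8aR)-8a-methoxy-4,7-dimethyl-2-(2-methylprop-1-en-1-yl)octahydro-6H-chromen-6-one (trans-fused), via hydroxy dione 19 (not isolated), via hemiketal 20 (not isolated)
Conditions: AcOH–THF–H2O (3:1:1), 20 °C; evaporate (PhMe azeotrope); DBU (0.2 equiv), PhMe, 20 °C, Ar; then MeOH (20 equiv), PPTS (0.5 equiv), 20 °C
Reagents that add atoms: methanol, CO
Why: Base epimerisation of α-carbonyl centres coupled to ring-chain tautomerism and acid-catalysed mixed ketal formation: after desilylation C2 and C5 both equilibrate under DBU while the C4′ hydroxyl adds reversibly to the C1 carbonyl, and only the (2S,5S)-dione can form a trans-fused hemiketal in which the ring methyl, the pyran methyl and the alkenyl group are all equatorial, so the mixture should drain into that isomer, which PPTS and methanol then lock as the anomerically stabilised methyl ketal (C2, C5 and the ketal carbon set by thermodynamic relay from the side-chain stereocentres).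

Step 12
Reactants: 21 (2R,4R,4aS,7S,8aR)-8a-methoxy-4,7-dimethyl-2-(2-methylprop-1-en-1-yl)octahydro-6H-chromen-6-one
Product: 23 (2S,4R,5S)-4-hydroxy-2-[(2R,4R)-4-hydroxy-6-methylhept-5-en-2-yl]-5-methylcyclohexan-1-one, via ketal alcohol 22 (not isolated)
Conditions: LiBH(s-Bu)3, THF, −78 °C; then AcOH–H2O–THF, 20 °C
Reagents that add atoms: water, O
Why: Bulky trialkylborohydride reduction, in which hydride should approach the conformationally locked 2-methylcyclohexanone unit along the equatorial trajectory to give the axial C4 alcohol cis to the equatorial methyl group (substrate control) while C1 is masked, after which mild aqueous acid hydrolyses the 2-methoxytetrahydropyran ketal to release the C1 ketone and the C4′ carbinol.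

Step 13
Reactants: 23 (2S,4R,5S)-4-hydroxy-2-[(2R,4R)-4-hydroxy-6-methylhept-5-en-2-yl]-5-methylcyclohexan-1-one
Product: 24 (2S,4R,5S)-4-(acetyloxy)-2-[(2R,4R)-4-(acetyloxy)-6-methylhept-5-en-2-yl]-5-methylcyclohexan-1-one
Conditions: Ac2O, pyridine, DMAP (cat.), CH2Cl2, 0 → 20 °C
Reagents that add atoms: acetic anhydride, CC(=O)OC(C)=O
Why: DMAP-catalysed acetylation esterifies the axial ring carbinol and the allylic side-chain carbinol in one operation while C1 is still a ketone, which is what differentiates the three oxygens, and C2 stays in its thermodynamically preferred equatorial configuration.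

Step 14
Reactants: 24 (2S,4R,5S)-4-(acetyloxy)-2-[(2R,4R)-4-(acetyloxy)-6-methylhept-5-en-2-yl]-5-methylcyclohexan-1-one
Product: 25 (1R,2S,4R,5S)-4-(acetyloxy)-2-[(2R,4R)-4-(acetyloxy)-6-methylhept-5-en-2-yl]-5-methylcyclohexan-1-ol
Conditions: NaBH4, CeCl3·7H2O, MeOH, −78 °C
Reagents that add atoms: none
Why: Luche-type borohydride reduction, in which the small hydride donor should attack the axial face of the 2-alkylcyclohexanone (only axial hydrogens at C3 and C5 on that face) to give the equatorial C1 alcohol trans to the side chain (substrate control), with both acetates inert at −78 °C.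

Step 15
Reactants: 25 (1R,2S,4R,5S)-4-(acetyloxy)-2-[(2R,4R)-4-(acetyloxy)-6-methylhept-5-en-2-yl]-5-methylcyclohexan-1-ol
Product: 26 (1R,2S,4R,5S)-4-(acetyloxy)-2-[(2R,4R)-4-(acetyloxy)-6-methylhept-5-en-2-yl]-5-methylcyclohexyl (2Z)-2-methylbut-2-enoate
Conditions: angelic acid, 2,4,6-Cl3C6H2COCl, Et3N, PhMe, 20 °C; then 25, 75 °C
Reagents that add atoms: angelic acid [(2Z)-2-methylbut-2-enoic acid], C/C=C(/C)C(=O)O
Why: Yamaguchi-type esterification through the angelic 2,4,6-trichlorobenzoic mixed anhydride acylates hindered secondary alcohols without the Z-to-E isomerisation (angelate to tiglate) that acid chloride or DMAP-based methods tend to cause, and the acetates do not react.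

**Compound list**

1 | (3R)-5-methoxy-3-methyl-5-oxopentanoic acid | COC(=O)C[C@H](C)CC(=O)O | starting material
2 | methyl (3S)-5-chloro-3-methyl-5-oxopentanoate | COC(=O)C[C@H](C)CC(Cl)=O | intermediate (not isolated)
3 | methyl (3R)-3,7-dimethyl-5-oxooct-6-enoate | COC(=O)C[C@H](C)CC(=O)C=C(C)C | intermediate
4 | methyl (3R,5R)-5-hydroxy-3,7-dimethyloct-6-enoate | COC(=O)C[C@H](C)C[C@H](C=C(C)C)O | intermediate
5 | methyl (3R,5R)-3,7-dimethyl-5-[(triethylsilyl)oxy]oct-6-enoate | COC(=O)C[C@H](C)C[C@H](C=C(C)C)O[Si](CC)(CC)CC | intermediate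
6 | (3R,5R)-N-methoxy-N,3,7-trimethyl-5-[(triethylsilyl)oxy]oct-6-enamide | CON(C)C(=O)C[C@H](C)C[C@H](C=C(C)C)O[Si](CC)(CC)CC | intermediate
7 | (4R,6R)-4,8-dimethyl-6-[(triethylsilyl)oxy]non-7-en-2-one | CC(=O)C[C@H](C)C[C@H](C=C(C)C)O[Si](CC)(CC)CC | intermediate
8 | 2-nitroethan-1-ol | OCC[N+](=O)[O-] | starting material
9 | acetaldehyde | CC=O | starting material
10 | 2-nitrobutane-1,3-diol (diastereomer mixture) | CC(O)C(CO)[N+](=O)[O-] | intermediate
11 | 3-hydroxy-2-nitrobutyl 2,2-dimethylpropanoate | CC(O)C(COC(=O)C(C)(C)C)[N+](=O)[O-] | intermediate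
12 | 3-[(methylsulfonyl)oxy]-2-nitrobutyl 2,2-dimethylpropanoate | CC(OS(C)(=O)=O)C(COC(=O)C(C)(C)C)[N+](=O)[O-] | intermediate (not isolated)
13 | (2E)-2-nitrobut-2-en-1-yl 2,2-dimethylpropanoate | C/C=C(/[N+](=O)[O-])COC(=O)C(C)(C)C | intermediate
14 | lithium (4R,6R)-4,8-dimethyl-6-[(triethylsilyl)oxy]nona-1,7-dien-2-olate | C=C(O[Li])C[C@H](C)C[C@H](C=C(C)C)O[Si](CC)(CC)CC | intermediate (not isolated)
15 | (7R,9R)-3,7,11-trimethyl-2-nitro-9-[(triethylsilyl)oxy]dodeca-1,10-dien-5-one (both C3 epimers) | C=C([N+](=O)[O-])C(C)CC(=O)C[C@H](C)C[C@H](C=C(C)C)O[Si](CC)(CC)CC | intermediate (not isolated)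
16 | 5-methyl-2-[(2R,4R)-6-methyl-4-[(triethylsilyl)oxy]hept-5-en-2-yl]-4-nitrocyclohexan-1-one (ring epimers) | CC1CC(=O)C(CC1[N+](=O)[O-])[C@H](C)C[C@H](C=C(C)C)O[Si](CC)(CC)CC | intermediate
17 | sodium nitronate of 16 | CC1CC(=O)C(CC1=[N+]([O-])[O-])[C@H](C)C[C@H](C=C(C)C)O[Si](CC)(CC)CC.[Na+] | intermediate (not isolated)
18 | 2-methyl-5-[(2R,4R)-6-methyl-4-[(triethylsilyl)oxy]hept-5-en-2-yl]cyclohexane-1,4-dione (ring epimers) | CC1CC(=O)C(CC1=O)[C@H](C)C[C@H](C=C(C)C)O[Si](CC)(CC)CC | intermediate
19 | 2-[(2R,4R)-4-hydroxy-6-methylhept-5-en-2-yl]-5-methylcyclohexane-1,4-dione (equilibrating ring epimers) | CC1CC(=O)C(CC1=O)[C@H](C)C[C@H](C=C(C)C)O | intermediate (not isolated)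
20 | (2R,4R,4aS,7S,8aR)-8a-hydroxy-4,7-dimethyl-2-(2-methylprop-1-en-1-yl)octahydro-6H-chromen-6-one (trans-fused hemiketal) | O[C@@]12C[C@H](C)C(=O)C[C@H]1[C@H](C)C[C@H](C=C(C)C)O2 | intermediate (not isolated)
21 | (2R,4R,4aS,7S,8aR)-8a-methoxy-4,7-dimethyl-2-(2-methylprop-1-en-1-yl)octahydro-6H-chromen-6-one (trans-fused) | CO[C@@]12C[C@H](C)C(=O)C[C@H]1[C@H](C)C[C@H](C=C(C)C)O2 | intermediate
22 | (2R,4R,4aS,6R,7S,8aR)-8a-methoxy-4,7-dimethyl-2-(2-methylprop-1-en-1-yl)octahydro-2H-chromen-6-ol | CO[C@@]12C[C@H](C)[C@H](O)C[C@H]1[C@H](C)C[C@H](C=C(C)C)O2 | intermediate (not isolated)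
23 | (2S,4R,5S)-4-hydroxy-2-[(2R,4R)-4-hydroxy-6-methylhept-5-en-2-yl]-5-methylcyclohexan-1-one | O=C1C[C@H](C)[C@H](O)C[C@H]1[C@H](C)C[C@H](C=C(C)C)O | intermediate
24 | (2S,4R,5S)-4-(acetyloxy)-2-[(2R,4R)-4-(acetyloxy)-6-methylhept-5-en-2-yl]-5-methylcyclohexan-1-one | O=C1C[C@H](C)[C@H](OC(C)=O)C[C@H]1[C@H](C)C[C@H](C=C(C)C)OC(C)=O | intermediate
25 | (1R,2S,4R,5S)-4-(acetyloxy)-2-[(2R,4R)-4-(acetyloxy)-6-methylhept-5-en-2-yl]-5-methylcyclohexan-1-ol | O[C@@H]1C[C@H](C)[C@H](OC(C)=O)C[C@H]1[C@H](C)C[C@H](C=C(C)C)OC(C)=O | intermediate
26 | (1R,2S,4R,5S)-4-(acetyloxy)-2-[(2R,4R)-4-(acetyloxy)-6-methylhept-5-en-2-yl]-5-methylcyclohexyl (2Z)-2-methylbut-2-enoate | C/C=C(/C)C(=O)O[C@@H]1C[C@H](C)[C@H](OC(C)=O)C[C@H]1[C@H](C)C[C@H](C=C(C)C)OC(C)=O | target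

**Step count**

Total steps: 15. Longest linear sequence: 12 (steps 1–5 and 9–15); steps 6–8 are a three-step branch to reagent 13.

**Steps most likely to fail, with fallbacks**

Step 9. What may go wrong: base-triggered oligomerisation of the liberated 2-nitro-1-alkene, or enolate equilibration before the first C–C bond forms, which would scramble the regiochemistry of the annulation. The fallback sets out from 7 and comes back at 16, and moves the whole sequence into the neutral enamine manifold. Ketone 7 is condensed with pyrrolidine (TiCl4, PhMe, 0 °C) to its enamine, whose methylene-terminus isomer 1-[(4S,6R)-4,8-dimethyl-6-[(triethylsilyl)oxy]nona-1,7-dien-2-yl]pyrrolidine F1 is the one able to attack the β-substituted nitroalkene. F1 is combined with 13 in MeCN at −20 → 20 °C, so that addition, loss of pivalate and ring closure all run through enamine and iminium intermediates, as in the classical enamine version of this carbocyclisation. Hydrolysis with aqueous AcOH should then deliver 16.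

Step 11. What may go wrong: the thermodynamic preference for the trans-fused hemiketal may be too small, or epimerisation too slow, so that ring epimers persist; prolonged acid could also ionise the allylic C–O bond. The fallback sets out from 19 and comes back at 21, and replaces the one-pot funnel by resolution through selective ketalisation with recycling. The DBU-equilibrated mixture is ketalised under kinetic conditions (PPTS, MeOH, 0 °C, short contact), which should trap only the hemiketal-forming (2S,5S)-isomer as 21. Chromatography separates 21 from the unketalised ring-epimeric trans-dione, (2R,5R)-2-[(2R,4R)-4-hydroxy-6-methylhept-5-en-2-yl]-5-methylcyclohexane-1,4-dione F2, which is returned to the DBU equilibration and cycled.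

Step 14. What may go wrong: poor facial selectivity of hydride delivery, giving the axial C1 alcohol. The fallback sets out from 24 and comes back at 26, and inverts instead of selecting. LiBH(s-Bu)3 in THF at −78 °C should give, by equatorial attack, the axial alcohol (1S,2S,4R,5S)-4-(acetyloxy)-2-[(2R,4R)-4-(acetyloxy)-6-methylhept-5-en-2-yl]-5-methylcyclohexan-1-ol F3. A Mitsunobu esterification with angelic acid (PPh3, diisopropyl azodicarboxylate, PhMe, 0 → 20 °C) then installs the angelate with inversion at C1, reaching 26 directly and bypassing 25 and step 15.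

**Further compounds**

F1 | step 9 | 1-[(4S,6R)-4,8-dimethyl-6-[(triethylsilyl)oxy]nona-1,7-dien-2-yl]pyrrolidine | C=C(N1CCCC1)C[C@H](C)C[C@H](C=C(C)C)O[Si](CC)(CC)CC
F2 | step 11 | (2R,5R)-2-[(2R,4R)-4-hydroxy-6-methylhept-5-en-2-yl]-5-methylcyclohexane-1,4-dione | O=C1C[C@@H](C)C(=O)C[C@@H]1[C@H](C)C[C@H](C=C(C)C)O
F3 | step 14 | (1S,2S,4R,5S)-4-(acetyloxy)-2-[(2R,4R)-4-(acetyloxy)-6-methylhept-5-en-2-yl]-5-methylcyclohexan-1-ol | O[C@H]1C[C@H](C)[C@H](OC(C)=O)C[C@H]1[C@H](C)C[C@H](C=C(C)C)OC(C)=O
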